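**Retrosynthetic overview**
1. The C6–C7 bond, the ten-membered ring and C7 are made last, by a proposed nickel-catalysed asymmetric reductive coupling of a (Z)-alkenyl iodide with a γ-chlorobutenolide (from a 3,4-disubstituted furan by singlet oxygen, then SOCl2).
2. Ring A comes from a Birch-derived vinylogous ester by a Stork–Danheiser sequence: C10 alkylation with a furylmethyl bromide anti to the C2 branch, then MeLi/acid; the C14 oxygen is set by enolate hydroxylation and redox inversion.
3. Quaternary C1 is set by diastereotopic-group-selective ketalization of the prochiral Birch bis(enol ether), steered by a temporary 2R carbinol; C2 is then reset to S by oxidation and a second CBS reduction.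
4. Building blocks: 3,5-dimethoxybenzoic acid; (1Z)-3-bromo-1-iodo-2-methylprop-1-ene (from propargyl alcohol); 3-(bromomethyl)-4-methylfuran (from ethyl but-2-ynoate and 4-phenyloxazole).
5. Ring order: ring A (from the arene), then the butenolide (from the furan), then the ten-membered ring.

Assumption: locants follow the briarane skeleton (C1 quaternary ring-fusion carbon with Me-15; C2 isobutyryloxy; C5=C6 with Me-16; C7 lactone O–CH; C8=C17 with Me-18; C19 lactone C=O; C10 ring-fusion CH; C11=C12 with Me-20; C13 C=O; C14 OAc), the target being 1R,2S,5Z,7R,10R,14S; organometallic, amide-base and CBS reagents are bought as solutions.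

**Step 1**
Reactants: 1 prop-2-yn-1-ol
Product: 3 (2Z)-3-iodo-2-methylprop-2-en-1-ol, via alkenylmagnesium alkoxide 2 (not isolated)
Conditions: MeMgBr (2.5 equiv), CuI (10 mol %), THF, −10 °C to rt; then I2, −78 to 0 °C
Reagents that add atoms: methylmagnesium bromide C[Mg]Br; iodine II
Why: Copper-catalysed, alkoxide-directed anti carbomagnesiation puts methyl on the internal carbon and magnesium on the terminal carbon cis to CH2O (chelate 2), and iodinolysis with retention gives the Z iodoalkene needed for the cis C5=C6 ring olefin.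

**Step 2**
Reactants: 3 (2Z)-3-iodo-2-methylprop-2-en-1-ol
Product: 4 (1Z)-3-bromo-1-iodo-2-methylprop-1-ene
Conditions: CBr4, PPh3, CH2Cl2, 0 °C
Reagents that add atoms: carbon tetrabromide BrC(Br)(Br)Br
Why: Appel bromination (SN2 at the primary allylic carbon) leaves the alkenyl iodide and its Z geometry untouched.

**Step 3**
Reactants: 5 ethyl but-2-ynoate; 6 4-phenyl-1,3-oxazole
Product: 8 ethyl 4-methylfuran-3-carboxylate, via oxazole cycloadduct 7 (not isolated)
Conditions: neat, sealed tube, 200 °C
Reagents that add atoms: none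
Why: Diels–Alder addition of the alkyne across C2/C5 of the oxazole and retro-Diels–Alder loss of benzonitrile from 7 give the 3,4-disubstituted furan, the same product from either orientation of addition.

**Step 4**
Reactants: 8 ethyl 4-methylfuran-3-carboxylate
Product: 9 (4-methylfuran-3-yl)methanol
Conditions: LiAlH4, Et2O, 0 °C
Reagents that add atoms: none
Why: LiAlH4 reduction of the ester to the primary alcohol; the furan is inert.

**Step 5**
Reactants: 9 (4-methylfuran-3-yl)methanol
Product: 10 3-(bromomethyl)-4-methylfuran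
Conditions: CBr4, PPh3, CH2Cl2, −20 °C (used at once)
Reagents that add atoms: carbon tetrabromide BrC(Br)(Br)Br
Why: Appel bromination under neutral conditions gives the acid-sensitive furylmethyl bromide.

**Step 6**
Reactants: 11 3,5-dimethoxybenzoic acid
Product: 13 Birch acid, via dilithium dienediolate 12 (not isolated)
Conditions: Li (3 equiv), NH3(l)/THF, −78 °C; then MeI; then NH4Cl (work-up at pH 6)
Reagents that add atoms: iodomethane CI
Why: Birch reductive alkylation: the benzoate is reduced to the 1,4-dihydro dianion 12, which is C-methylated at the carboxylate-bearing carbon to give the still prochiral quaternary C1 flanked by two enantiotopic methyl enol ethers.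

**Step 7**
Reactants: 13 Birch acid
Product: 14 methyl ketone
Conditions: MeLi (2.2 equiv), Et2O, 0 °C to rt; aq. NH4Cl
Reagents that add atoms: methyllithium [Li]C
Why: Addition of two equivalents of MeLi to the carboxylic acid stops at the stable dilithium gem-diolate, which gives the methyl ketone on work-up (the new methyl is C3).

**Step 8**
Reactants: 14 methyl ketone; 4 (1Z)-3-bromo-1-iodo-2-methylprop-1-ene
Product: 16 iodoalkenyl ketone, via lithium enolate 15 (not isolated)
Conditions: LiN(iPr)2, THF, −78 °C; then 4, −78 to −20 °C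
Reagents that add atoms: none
Why: The methyl group is the only enolizable position (C1 is quaternary), so enolate 15 forms cleanly and is alkylated (SN2) by the allylic bromide, installing C4–C6 with the Z iodoalkene intact.

**Step 9**
Reactants: 16 iodoalkenyl ketone
Product: 17 (2R)-carbinol
Conditions: (S)-2-methyl-CBS-oxazaborolidine (20 mol %), catecholborane, toluene, −78 °C
Reagents that add atoms: none
Why: Corey–Bakshi–Shibata reduction: with the quaternary ring carbon as the large and the CH2 chain as the small group, the (S)-catalyst gives the 2R carbinol, a temporary stereocentre used only to steer step 10.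

**Step 10**
Reactants: 17 (2R)-carbinol
Product: 18 bicyclic ketal
Conditions: pyridinium p-toluenesulfonate (5 mol %), 4 Å MS, CH2Cl2, −20 °C to rt
Reagents that add atoms: none
Why: Acid-catalysed intramolecular hydroalkoxylation (ketalization) of one of the two diastereotopic enol ethers under thermodynamic control: the 2R carbinol can keep its side chain exo (towards the one-carbon bridge C14) in the 6-oxabicyclo[3.2.1]octene only by adding to the enol ether carbon that becomes C13, which makes C1 stereogenic with the configuration of the target.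

**Step 11**
Reactants: 18 bicyclic ketal
Product: 20 (2R)-hydroxy vinylogous ester, via keto ketal 19 (not isolated)
Conditions: 0.1 M aq. oxalic acid, THF, 0 °C; then DBU, CH2Cl2, rt
Reagents that add atoms: water O
Why: The remaining methyl enol ether hydrolyses faster than the bicyclic ketal (whose ring opening is reversible) to give 19, and E1cB elimination then expels the ring oxygen (loss of methoxide would give an anti-Bredt enol ether), which delivers regiospecifically the vinylogous ester with its carbonyl at C11 and frees the C2 hydroxyl without touching C1.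

**Step 12**
Reactants: 20 (2R)-hydroxy vinylogous ester
Product: 21 vinylogous ester ketone
Conditions: Dess–Martin periodinane, pyridine, CH2Cl2, 0 °C
Reagents that add atoms: none
Why: Dess–Martin oxidation of the secondary alcohol removes the temporary 2R centre now that C1 is fixed; the vinylogous ester is not affected.

**Step 13**
Reactants: 21 vinylogous ester ketone
Product: 22 (2S)-hydroxy vinylogous ester
Conditions: (R)-2-methyl-CBS-oxazaborolidine (20 mol %), catecholborane, toluene/CH2Cl2, −78 °C
Reagents that add atoms: none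
Why: A second Corey–Bakshi–Shibata reduction, now with the (R)-catalyst, sets the natural 2S carbinol under reagent control, the dialkyl ketone being far more reactive than the vinylogous ester carbonyl.

**Step 14**
Reactants: 22 (2S)-hydroxy vinylogous ester
Product: 23 silyl ether
Conditions: TBSOTf, 2,6-lutidine, CH2Cl2, −78 to 0 °C
Reagents that add atoms: tert-butyldimethylsilyl triflate CC(C)(C)[Si](C)(C)OS(=O)(=O)C(F)(F)F
Why: Silylation of the hindered neopentyl-type alcohol gives a robust ether that survives the amide-base, organometallic and acidic steps that follow and makes the C2 branch the large group on C1.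

**Step 15**
Reactants: 23 silyl ether; 10 3-(bromomethyl)-4-methylfuran
Product: 25 C10-furylmethyl vinylogous ester, via lithium dienolate 24 (not isolated)
Conditions: LiN(iPr)2, THF, −78 °C; then 10, DMPU, −78 to −40 °C
Reagents that add atoms: none
Why: Stork–Danheiser kinetic alkylation: the amide base removes a proton from C10, the only α′ position, and the cross-conjugated dienolate 24 is alkylated on the face anti to the bulky silyloxyalkyl branch of the adjacent quaternary C1, setting C10 with C9 trans to C2.

**Step 16**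
Reactants: 25 C10-furylmethyl vinylogous ester
Product: 27 enone, via tertiary carbinol 26 (not isolated)
Conditions: MeLi, CeCl3, THF, −78 °C; then 1 M HCl, THF, 0 °C
Reagents that add atoms: methyllithium [Li]C; water O
Why: Stork–Danheiser carbonyl transposition: the organocerium methyl reagent adds 1,2 to the hindered vinylogous ester carbonyl without iodine–metal exchange, and acid hydrolysis of the enol ether in 26 followed by loss of water gives the 3-methyl enone with the carbonyl at C13 and Me-20 on C11.

**Step 17**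
Reactants: 27 enone
Product: 29 14-epi-hydroxy enone, via lithium dienolate 28 (not isolated)
Conditions: LiN(iPr)2, THF, −78 °C; then 3-phenyl-2-(phenylsulfonyl)oxaziridine, −78 °C
Reagents that add atoms: 3-phenyl-2-(phenylsulfonyl)oxaziridine O=S(=O)(c1ccccc1)N1OC1c1ccccc1
Why: Kinetic α′-deprotonation at C14 gives the cross-conjugated dienolate 28, which the Davis oxaziridine hydroxylates anti to the bulky C2 branch (mainly the 14-epi alcohol, cis to Me-15), an outcome that does not matter because C14 is reset in steps 18 and 19.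

**Step 18**
Reactants: 29 14-epi-hydroxy enone
Product: 30 ene-1,2-dione
Conditions: Dess–Martin periodinane, pyridine, CH2Cl2, 0 °C
Reagents that add atoms: none
Why: Dess–Martin oxidation of the α-ketol to the 1,2-dione erases C14 so that both epimers converge; buffered, cold conditions keep the γ-hydrogen at C10 from enolizing.

**Step 19**
Reactants: 30 ene-1,2-dione
Product: 31 (14S)-hydroxy enone
Conditions: NaBH4, MeOH/CH2Cl2, −78 °C
Reagents that add atoms: none
Why: Chemoselective hydride reduction of a saturated ketone beside an enone: NaBH4 attacks the non-conjugated C14 carbonyl from the face anti to the bulky C2 branch on C1, so the hydroxyl ends cis to C2 and trans to Me-15 (14S).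

**Step 20**
Reactants: 31 (14S)-hydroxy enone
Product: 32 acetate
Conditions: Ac2O, 4-(dimethylamino)pyridine, pyridine, CH2Cl2, 0 °C
Reagents that add atoms: acetic anhydride CC(=O)OC(C)=O
Why: DMAP-catalysed acetylation of the ketol hydroxyl, the only free OH.

**Step 21**
Reactants: 32 acetate
Product: 33 C2 alcohol
Conditions: HF·pyridine, pyridine, THF, 0 °C to rt
Reagents that add atoms: none
Why: Fluoride-mediated desilylation under buffered acidic conditions frees the C2 hydroxyl without acetyl migration or epimerization at C14.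

**Step 22**
Reactants: 33 C2 alcohol
Product: 34 acetate isobutyrate furan
Conditions: isobutyryl chloride, pyridine, 4-(dimethylamino)pyridine (cat.), CH2Cl2, 0 °C to rt
Reagents that add atoms: 2-methylpropanoyl chloride CC(C)C(Cl)=O
Why: DMAP-catalysed acylation of the hindered secondary alcohol with the acid chloride installs the isobutyrate before the base-sensitive butenolide exists.

**Step 23**
Reactants: 34 acetate isobutyrate furan
Product: 36 γ-hydroxybutenolide, via furan endoperoxide 35 (not isolated)
Conditions: O2, visible light, tetraphenylporphyrin (cat.), iPr2NEt, CH2Cl2, −78 °C to rt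
Reagents that add atoms: dioxygen O=O
Why: Singlet-oxygen [4+2] cycloaddition to the electron-rich furan (much faster than ene reaction at the iodoalkene or attack on the enone) gives 35, and the hindered amine removes the less hindered bridgehead hydrogen (at C19, next to the methyl-bearing carbon) in a Kornblum–DeLaMare-type fragmentation, giving the γ-hydroxybutenolide with C=O at C19 and the hemiacetal at C7.

**Step 24**
Reactants: 36 γ-hydroxybutenolide
Product: 37 γ-chlorobutenolide
Conditions: SOCl2, DMF (cat.), CH2Cl2, 0 °C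
Reagents that add atoms: thionyl chloride O=S(Cl)Cl
Why: Pseudo-acid chloride formation: the hemiacetal hydroxyl is exchanged for chloride through its chlorosulfite and the acyl-oxocarbenium ion, and the epimer mixture at C7 is of no consequence for step 25.

**Step 25**
Reactants: 37 γ-chlorobutenolide
Product: 38 target
Conditions: NiCl2·glyme (20 mol %), chiral 4,4'-diisopropyl-2,2'-bi(2-oxazoline) (24 mol %, enantiomer giving the 7R configuration), Mn powder (3 equiv), NaI (0.5 equiv), DMA/THF 1:1, 0 °C, syringe-pump addition of 37 (final 2 mM)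
Reagents that add atoms: none
Why: Proposed new method: an intramolecular, stereoconvergent nickel-catalysed reductive cross-electrophile coupling in which zerovalent nickel (formed by manganese) inserts into the alkenyl iodide with retention of the Z geometry, a monovalent nickel halide abstracts chlorine from the γ-chlorobutenolide to give a planar, captodatively stabilised 2-oxofuranyl radical (both C7 epimers converge), the alkenylnickel captures this radical at the γ-carbon (the α-carbon is blocked by its methyl group) and reductive elimination from trivalent nickel inside the chiral bis(oxazoline) pocket forges C6–C7, closes the ten-membered ring and sets C7 (R) under ligand control reinforced by the trans ring fusion; the closest known reaction type is the nickel/bis(oxazoline)-catalysed enantioconvergent reductive coupling of alkenyl halides with benzylic or α-carbonyl chlorides, which has not been shown for γ-halobutenolides or for medium-ring closure.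

**Compound list**
1 | prop-2-yn-1-ol | C#CCO | starting material
2 | alkenylmagnesium alkoxide: bromomagnesium (2Z)-3-(bromomagnesio)-2-methylprop-2-en-1-olate | Br[Mg]OC/C(C)=C\[Mg]Br | intermediate
3 | (2Z)-3-iodo-2-methylprop-2-en-1-ol | OC/C(C)=C\I | intermediate
4 | (1Z)-3-bromo-1-iodo-2-methylprop-1-ene | BrC/C(C)=C\I | intermediate
5 | ethyl but-2-ynoate | CCOC(=O)C#CC | starting material
6 | 4-phenyl-1,3-oxazole | c1ccc(cc1)-c1cocn1 | starting material
7 | oxazole cycloadduct: ethyl 6-methyl-3-phenyl-7-oxa-2-azabicyclo[2.2.1]hepta-2,5-diene-5-carboxylate (racemic) | CCOC(=O)C1=C(C)C2N=C(c3ccccc3)C1O2 | intermediate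
8 | ethyl 4-methylfuran-3-carboxylate | CCOC(=O)c1cocc1C | intermediate
9 | (4-methylfuran-3-yl)methanol | OCc1cocc1C | intermediate
10 | 3-(bromomethyl)-4-methylfuran | BrCc1cocc1C | intermediate
11 | 3,5-dimethoxybenzoic acid | COc1cc(OC)cc(c1)C(=O)O | starting material
12 | dilithium dienediolate: dilithium (3,5-dimethoxycyclohexa-2,5-dien-1-ylidene)methanediolate | [Li+].[Li+].COC1=CC(=C([O-])[O-])C=C(OC)C1 | intermediate
13 | Birch acid: 3,5-dimethoxy-1-methylcyclohexa-2,5-diene-1-carboxylic acid | COC1=CC(C)(C(=O)O)C=C(OC)C1 | intermediate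
14 | methyl ketone: 1-(3,5-dimethoxy-1-methylcyclohexa-2,5-dien-1-yl)ethan-1-one | COC1=CC(C)(C(C)=O)C=C(OC)C1 | intermediate
15 | lithium enolate: lithium 1-(3,5-dimethoxy-1-methylcyclohexa-2,5-dien-1-yl)ethen-1-olate | [Li+].COC1=CC(C)(C(=C)[O-])C=C(OC)C1 | intermediate
16 | iodoalkenyl ketone: (4Z)-1-(3,5-dimethoxy-1-methylcyclohexa-2,5-dien-1-yl)-5-iodo-4-methylpent-4-en-1-one | COC1=CC(C)(C(=O)CC/C(C)=C\I)C=C(OC)C1 | intermediate
17 | (2R)-carbinol: (1R,4Z)-1-(3,5-dimethoxy-1-methylcyclohexa-2,5-dien-1-yl)-5-iodo-4-methylpent-4-en-1-ol | COC1=CC(C)([C@H](O)CC/C(C)=C\I)C=C(OC)C1 | intermediate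
18 | bicyclic ketal: (1R,5S,7R)-7-[(3Z)-4-iodo-3-methylbut-3-en-1-yl]-3,5-dimethoxy-1-methyl-6-oxabicyclo[3.2.1]oct-2-ene | CO[C@]12C[C@](C)(C=C(OC)C1)[C@@H](CC/C(C)=C\I)O2 | intermediate
19 | keto ketal: (1S,5S,7R)-7-[(3Z)-4-iodo-3-methylbut-3-en-1-yl]-5-methoxy-1-methyl-6-oxabicyclo[3.2.1]octan-3-one (stereocentres as in 18) | CO[C@]12C[C@](C)(CC(=O)C1)[C@@H](CC/C(C)=C\I)O2 | intermediate
20 | (2R)-hydroxy vinylogous ester: (5R)-5-[(1R,4Z)-1-hydroxy-5-iodo-4-methylpent-4-en-1-yl]-3-methoxy-5-methylcyclohex-2-en-1-one | COC1=CC(=O)C[C@](C)([C@H](O)CC/C(C)=C\I)C1 | intermediate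
21 | vinylogous ester ketone: (5R)-5-[(4Z)-5-iodo-4-methylpent-4-enoyl]-3-methoxy-5-methylcyclohex-2-en-1-one | COC1=CC(=O)C[C@](C)(C(=O)CC/C(C)=C\I)C1 | intermediate
22 | (2S)-hydroxy vinylogous ester: (5R)-5-[(1S,4Z)-1-hydroxy-5-iodo-4-methylpent-4-en-1-yl]-3-methoxy-5-methylcyclohex-2-en-1-one | COC1=CC(=O)C[C@](C)([C@@H](O)CC/C(C)=C\I)C1 | intermediate
23 | silyl ether: (5R)-5-[(1S,4Z)-1-{[tert-butyl(dimethyl)silyl]oxy}-5-iodo-4-methylpent-4-en-1-yl]-3-methoxy-5-methylcyclohex-2-en-1-one | COC1=CC(=O)C[C@](C)([C@@H](O[Si](C)(C)C(C)(C)C)CC/C(C)=C\I)C1 | intermediate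
24 | lithium dienolate of 23 (O-lithiated at C11, C10=C11) | [Li+].COC1=CC([O-])=C[C@](C)([C@@H](O[Si](C)(C)C(C)(C)C)CC/C(C)=C\I)C1 | intermediate
25 | C10-furylmethyl vinylogous ester: (5R,6S)-5-[(1S,4Z)-1-{[tert-butyl(dimethyl)silyl]oxy}-5-iodo-4-methylpent-4-en-1-yl]-3-methoxy-5-methyl-6-[(4-methylfuran-3-yl)methyl]cyclohex-2-en-1-one | COC1=CC(=O)[C@@H](Cc2cocc2C)[C@](C)([C@@H](O[Si](C)(C)C(C)(C)C)CC/C(C)=C\I)C1 | intermediate
26 | tertiary carbinol: 1,2-adduct of methyl to the C11 carbonyl of 25 (C11 epimers; other centres as in 25) | COC1=CC(C)(O)[C@@H](Cc2cocc2C)[C@](C)([C@@H](O[Si](C)(C)C(C)(C)C)CC/C(C)=C\I)C1 | intermediate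
27 | enone: (4R,5R)-5-[(1S,4Z)-1-{[tert-butyl(dimethyl)silyl]oxy}-5-iodo-4-methylpent-4-en-1-yl]-3,5-dimethyl-4-[(4-methylfuran-3-yl)methyl]cyclohex-2-en-1-one | O=C1C=C(C)[C@@H](Cc2cocc2C)[C@](C)([C@@H](O[Si](C)(C)C(C)(C)C)CC/C(C)=C\I)C1 | intermediate
28 | lithium dienolate of 27 (O-lithiated at C13, C13=C14) | [Li+].[O-]C=1C=C(C)[C@@H](Cc2cocc2C)[C@](C)([C@@H](O[Si](C)(C)C(C)(C)C)CC/C(C)=C\I)C=1 | intermediate
29 | 14-epi-hydroxy enone: (4R,5S,6R)-5-[(1S,4Z)-1-{[tert-butyl(dimethyl)silyl]oxy}-5-iodo-4-methylpent-4-en-1-yl]-6-hydroxy-3,5-dimethyl-4-[(4-methylfuran-3-yl)methyl]cyclohex-2-en-1-one (OH cis to the C5 methyl; major epimer) | O=C1C=C(C)[C@@H](Cc2cocc2C)[C@](C)([C@@H](O[Si](C)(C)C(C)(C)C)CC/C(C)=C\I)[C@H]1O | intermediate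
30 | ene-1,2-dione: (5R,6R)-6-[(1S,4Z)-1-{[tert-butyl(dimethyl)silyl]oxy}-5-iodo-4-methylpent-4-en-1-yl]-4,6-dimethyl-5-[(4-methylfuran-3-yl)methyl]cyclohex-3-ene-1,2-dione | O=C1C=C(C)[C@@H](Cc2cocc2C)[C@](C)([C@@H](O[Si](C)(C)C(C)(C)C)CC/C(C)=C\I)C1=O | intermediate
31 | (14S)-hydroxy enone: (4R,5S,6S)-5-[(1S,4Z)-1-{[tert-butyl(dimethyl)silyl]oxy}-5-iodo-4-methylpent-4-en-1-yl]-6-hydroxy-3,5-dimethyl-4-[(4-methylfuran-3-yl)methyl]cyclohex-2-en-1-one (OH trans to the C5 methyl) | O=C1C=C(C)[C@@H](Cc2cocc2C)[C@](C)([C@@H](O[Si](C)(C)C(C)(C)C)CC/C(C)=C\I)[C@@H]1O | intermediate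
32 | acetate: (1S,5R,6S)-6-[(1S,4Z)-1-{[tert-butyl(dimethyl)silyl]oxy}-5-iodo-4-methylpent-4-en-1-yl]-4,6-dimethyl-5-[(4-methylfuran-3-yl)methyl]-2-oxocyclohex-3-en-1-yl acetate | O=C1C=C(C)[C@@H](Cc2cocc2C)[C@](C)([C@@H](O[Si](C)(C)C(C)(C)C)CC/C(C)=C\I)[C@@H]1OC(C)=O | intermediate
33 | C2 alcohol: (1S,5R,6R)-6-[(1S,4Z)-1-hydroxy-5-iodo-4-methylpent-4-en-1-yl]-4,6-dimethyl-5-[(4-methylfuran-3-yl)methyl]-2-oxocyclohex-3-en-1-yl acetate | O=C1C=C(C)[C@@H](Cc2cocc2C)[C@](C)([C@@H](O)CC/C(C)=C\I)[C@@H]1OC(C)=O | intermediate
34 | acetate isobutyrate furan: (1S,4Z)-1-[(1R,2S,6R)-2-(acetyloxy)-1,5-dimethyl-6-[(4-methylfuran-3-yl)methyl]-3-oxocyclohex-4-en-1-yl]-5-iodo-4-methylpent-4-en-1-yl 2-methylpropanoate | O=C1C=C(C)[C@@H](Cc2cocc2C)[C@](C)([C@@H](OC(=O)C(C)C)CC/C(C)=C\I)[C@@H]1OC(C)=O | intermediate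
35 | furan endoperoxide: as 34 with the furylmethyl group replaced by (6-methyl-2,3,7-trioxabicyclo[2.2.1]hept-5-en-5-yl)methyl | O=C1C=C(C)[C@@H](CC2=C(C)C3OOC2O3)[C@](C)([C@@H](OC(=O)C(C)C)CC/C(C)=C\I)[C@@H]1OC(C)=O | intermediate
36 | γ-hydroxybutenolide: as 34 with the furylmethyl group replaced by (2-hydroxy-4-methyl-5-oxo-2,5-dihydrofuran-3-yl)methyl (both epimers at the hemiacetal carbon C7) | O=C1C=C(C)[C@@H](CC2=C(C)C(=O)OC2O)[C@](C)([C@@H](OC(=O)C(C)C)CC/C(C)=C\I)[C@@H]1OC(C)=O | intermediate
37 | γ-chlorobutenolide: as 34 with the furylmethyl group replaced by (2-chloro-4-methyl-5-oxo-2,5-dihydrofuran-3-yl)methyl (both epimers at C7) | O=C1C=C(C)[C@@H](CC2=C(C)C(=O)OC2Cl)[C@](C)([C@@H](OC(=O)C(C)C)CC/C(C)=C\I)[C@@H]1OC(C)=O | intermediate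
38 | target: (1R,2S,5Z,7R,10R,14S)-14-(acetyloxy)-2-(2-methylpropanoyloxy)-13-oxobriara-5,8(17),11-trien-19,7-olide (locants as in the assumption line) | CC(=O)O[C@@H]1C(=O)C=C(C)[C@H]2CC3=C(C)C(=O)O[C@@H]3/C=C(/C)CC[C@H](OC(=O)C(C)C)[C@@]21C | target

**Totals and risks**
Total step count: 25 (steps 1–2 and 3–5 are two short side branches). Longest linear sequence: 20 steps (steps 6–25, from 3,5-dimethoxybenzoic acid 11 to 38).

The three steps most likely to fail:

Step 25, the proposed new reductive macrocyclization. It may give oligomers, simple reduction of either halide, or the wrong C7 epimer. The fallback uses known chemistry; it sets out from 36 and comes back to the route at 38. Hydroxybutenolide 36 is treated with MeI and K2CO3 in DMF, which alkylates the ring-opened carboxylate and gives the open-chain methyl ester aldehyde F1. A Nozaki–Hiyama–Kishi macrocyclization (CrCl2 as the divalent chromium reductant, NiCl2 1 mol %, DMSO/THF, 2 mM) then adds the alkenylchromium formed from the Z iodide to the aldehyde and gives the ten-membered seco hydroxy ester F2. F2 lactonizes on treatment with pyridinium p-toluenesulfonate to 38; any C7 epimer is removed by chromatography.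

Step 10, the diastereotopic-group-selective ketalization. The exo/endo preference that sets C1 may be small. The fallback sets out from 16 and comes back at 22. Ketone 16 is half-hydrolysed (0.05 M oxalic acid, wet THF, 0 °C; then DBU) to the racemic vinylogous ester ketone F3. Reduction with (R)-2-methyl-CBS-oxazaborolidine and catecholborane sets C2 (S) under reagent control in both enantiomers and gives 22 together with its C1 epimer F4, which is separated by chromatography. This skips steps 9–13 at the cost of half the material.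

Step 19, together with step 18. The dione may enolize through C10, or NaBH4 may attack the wrong carbonyl or face. The fallback sets out from 30 and comes back at 33. HF·pyridine removes the silyl group of 30 to give the hydroxy dione F5. A chelation-controlled Narasaka–Prasad reduction (Et2BOMe, NaBH4, THF/MeOH, −78 °C) delivers hydride to the C14 carbonyl held in a boron chelate with the C2 hydroxyl and gives the syn diol F6. Selective acetylation of the less hindered ketol hydroxyl (Ac2O, pyridine, −20 °C) then gives 33.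

**Further compounds**
F1 | step 25 | (1S,4Z)-1-[(1R,2S,6R)-2-(acetyloxy)-6-[(2Z)-2-formyl-4-methoxy-3-methyl-4-oxobut-2-en-1-yl]-1,5-dimethyl-3-oxocyclohex-4-en-1-yl]-5-iodo-4-methylpent-4-en-1-yl 2-methylpropanoate | O=C1C=C(C)[C@@H](C/C(C=O)=C(\C)C(=O)OC)[C@](C)([C@@H](OC(=O)C(C)C)CC/C(C)=C\I)[C@@H]1OC(C)=O
F2 | step 25 | seco hydroxy ester: methyl ester of the (7R)-7-hydroxy acid of 38 (lactone opened, 8(17)Z, other centres as in 38) | CC(=O)O[C@@H]1C(=O)C=C(C)[C@H]2C/C(=C(\C)C(=O)OC)[C@H](O)/C=C(/C)CC[C@H](OC(=O)C(C)C)[C@@]21C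
F3 | step 10 | racemic 5-[(4Z)-5-iodo-4-methylpent-4-enoyl]-3-methoxy-5-methylcyclohex-2-en-1-one | COC1=CC(=O)CC(C)(C(=O)CC/C(C)=C\I)C1
F4 | step 10 | (5S)-5-[(1S,4Z)-1-hydroxy-5-iodo-4-methylpent-4-en-1-yl]-3-methoxy-5-methylcyclohex-2-en-1-one | COC1=CC(=O)C[C@@](C)([C@@H](O)CC/C(C)=C\I)C1
F5 | step 19 | (5R,6R)-6-[(1S,4Z)-1-hydroxy-5-iodo-4-methylpent-4-en-1-yl]-4,6-dimethyl-5-[(4-methylfuran-3-yl)methyl]cyclohex-3-ene-1,2-dione | O=C1C=C(C)[C@@H](Cc2cocc2C)[C@](C)([C@@H](O)CC/C(C)=C\I)C1=O
F6 | step 19 | (4R,5R,6S)-6-hydroxy-5-[(1S,4Z)-1-hydroxy-5-iodo-4-methylpent-4-en-1-yl]-3,5-dimethyl-4-[(4-methylfuran-3-yl)methyl]cyclohex-2-en-1-one | O=C1C=C(C)[C@@H](Cc2cocc2C)[C@](C)([C@@H](O)CC/C(C)=C\I)[C@@H]1O
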